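The six-membered carbocycle of the target (bicyclo[4.2.0]octane numbering: C1 methylated fusion carbon, C7 pyrone-bearing carbon) holds C3, with its methyl group, as a single carbon wedged between oxygenated C2 and olefinic C4. Deleting that C–CH3 unit contracts the skeleton to a bicyclo[3.2.0]heptane. Its deep cup lets C8 and quaternary C7 be set by exo alkylation. The key step puts the unit back. Chloro(methyl)carbene adds to the C2=C4 silyl enol ether of a fully substituted, enantiopure bicyclo[3.2.0]heptane carrying an endo CH2OTBS arm at C7, and the chlorocyclopropane opens to the 2-methylcyclohexenone. Dienyl triflate reduction, pyrone construction on the C7 arm and a final singlet-oxygen [4+2] addition across C2/C5 finish the route.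

Key step: step 14

Convention: every bicyclic compound keeps the target numbering: C1 C(CH3) fusion, C2, C3, C4, C5, C6 fusion CH, C7, C8. In the bicyclo[3.2.0] series C3 is absent and C2 is bonded to C4. Exo is the cyclobutane face carrying C1–CH3 and C6–H, and endo is the face carrying the larger ring.

Assumption: the lipase of step 5 follows the usual size rule for secondary alcohols and acetylates the (6R)-alcohol faster, so the required (1R,5S,6S)-alcohol is the one left unreacted.

Step 1
Reactants: 1 5-methylhex-5-en-2-one; 2 ethyl bromoacetate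
Product: 4 ethyl 3-hydroxy-3,6-dimethylhept-6-enoate (racemic), via Reformatsky reagent 3 (not isolated)
Conditions: Zn dust (cat. Me3SiCl activation), THF, 40 °C to reflux; aq NH4Cl
Reagents that add atoms: ethyl bromoacetate, CCOC(=O)CBr
Why: Reformatsky reaction, in which the weakly basic zinc enolate adds to the methyl ketone without enolising it and ignores the 1,1-disubstituted alkene; the racemic carbinol centre is destroyed in step 3.

Step 2
Reactants: 4 ethyl 3-hydroxy-3,6-dimethylhept-6-enoate
Product: 5 3-hydroxy-3,6-dimethylhept-6-enoic acid (racemic)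
Conditions: KOH, MeOH/H2O, rt; cold dilute HCl
Reagents that add atoms: potassium hydroxide, [K+].[OH-]
Why: Ester saponification at room temperature, mild enough to avoid retro-aldol cleavage of the tertiary β-hydroxy ester.

Step 3
Reactants: 5 3-hydroxy-3,6-dimethylhept-6-enoic acid
Product: 7 rac-1,4-dimethylbicyclo[3.2.0]hept-3-en-6-one (IUPAC locants; cis-fused), via vinylketene 6 (not isolated)
Conditions: Ac2O, KOAc, rt then 120 °C
Reagents that add atoms: none
Why: Acetylation and two eliminations of acetic acid from the mixed anhydride give vinylketene 6, whose intramolecular thermal ketene–alkene [2+2] cycloaddition bonds the ketene carbonyl carbon to the terminal CH2 and the ketene α-carbon to the methylated alkene carbon, so C1 and C6 arise together and are necessarily cis.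

Step 4
Reactants: 7 rac-1,4-dimethylbicyclo[3.2.0]hept-3-en-6-one
Product: 8 rac-endo-1,4-dimethylbicyclo[3.2.0]hept-3-en-6-ol
Conditions: NaBH4, MeOH, −20 to 0 °C
Reagents that add atoms: none
Why: Borohydride reduction, with hydride reaching the cyclobutanone from the open exo face, so the hydroxyl group ends up endo and a lipase-readable secondary alcohol results.

Step 5
Reactants: 8 rac-endo-1,4-dimethylbicyclo[3.2.0]hept-3-en-6-ol
Product: 9 (1R,5S,6S)-1,4-dimethylbicyclo[3.2.0]hept-3-en-6-ol
Conditions: immobilised Burkholderia cepacia lipase, vinyl acetate, MTBE, 30 °C, stopped just past half conversion; chromatography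
Reagents that add atoms: none
Why: Lipase-catalysed kinetic resolution by irreversible transesterification, in which the enantiomer whose larger carbinol substituent (the C6 fusion side) fits the large pocket should be acetylated and the slow alcohol is left enantiopure, fixing the absolute configuration of C1 and C6.

Step 6
Reactants: 9 (1R,5S,6S)-1,4-dimethylbicyclo[3.2.0]hept-3-en-6-ol
Product: 10 (1R,5S)-1,4-dimethylbicyclo[3.2.0]hept-3-en-6-one
Conditions: Dess–Martin periodinane, CH2Cl2, 0 °C to rt
Reagents that add atoms: none
Why: Dess–Martin oxidation under near-neutral conditions restores the cyclobutanone without moving the β,γ-alkene or disturbing C6.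

Step 7
Reactants: 10 (1R,5S)-1,4-dimethylbicyclo[3.2.0]hept-3-en-6-one
Product: 12 exo-C8-methyl cyclobutanone (10 with CH3 on C8, cis to C1–CH3), via lithium enolate 11 (not isolated)
Conditions: LiN(iPr)2 (slight excess), THF, −78 °C; MeI, −78 to −40 °C
Reagents that add atoms: iodomethane, CI
Why: Kinetic enolate alkylation, in which the amide removes a proton from the C8 methylene rather than the fusion C6–H (that would need a bridgehead cyclobutene enolate) and MeI enters on the exo face away from the cyclopentene, setting C8.

Step 8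
Reactants: 12 exo-C8-methyl cyclobutanone
Product: 14 C7-carbaldehyde (mixture of C7 epimers), via enol ether 13 (not isolated)
Conditions: Ph3P(CH2OMe)Cl, KOtBu (slight deficit to the salt), THF, 0 °C to rt; then 2 M aq HCl, rt
Reagents that add atoms: (methoxymethyl)triphenylphosphonium chloride, COC[P+](c1ccccc1)(c1ccccc1)c1ccccc1.[Cl-]; water, O
Why: Wittig methoxymethylenation followed by enol ether hydrolysis adds the carbon that later becomes C6 of the pyrone, the absence of free alkoxide protects C8, and the C7 epimer mixture is irrelevant because C7 is flattened again in step 9.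

Step 9
Reactants: 14 C7-carbaldehyde
Product: 16 quaternary aldehyde (C7: CH3 exo, CHO endo), via potassium enolate 15 (not isolated)
Conditions: KOtBu, THF, 0 °C; MeI
Reagents that add atoms: iodomethane, CI
Why: α-Alkylation of an α-branched aldehyde enolate, with C-methylation of the exocyclic enolate on the exo face despite the neighbouring C8 methyl, because the endo face is closed by C5 and its methyl group, which sets C7 as in the target.

Step 10
Reactants: 16 quaternary aldehyde
Product: 17 neopentyl alcohol (C7: CH3 exo, CH2OH endo)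
Conditions: NaBH4, MeOH, 0 °C
Reagents that add atoms: none
Why: Borohydride reduction of a non-enolisable aldehyde, which touches no stereocentre.

Step 11
Reactants: 17 neopentyl alcohol
Product: 18 TBS ether of 17
Conditions: TBSCl, imidazole, DMF, rt
Reagents that add atoms: tert-butyldimethylsilyl chloride, CC(C)(C)[Si](C)(C)Cl
Why: Silyl ether protection of the primary alcohol, chosen because the TBS group withstands chromium oxidants, butyllithium, amide bases and palladium–formate and is removed by fluoride.

Step 12
Reactants: 18 TBS ether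
Product: 19 bicyclo[3.2.0]heptenone (C2=O, C4=C5)
Conditions: CrO3, 3,5-dimethylpyrazole, CH2Cl2, −20 °C
Reagents that add atoms: chromium trioxide, O=[Cr](=O)=O
Why: Allylic oxidation with the CrO3–dimethylpyrazole complex, in which only the C2 methylene can end as a conjugated ketone, since C6–H is a strained fusion methine and the C5 methyl is primary.

Step 13
Reactants: 19 bicyclo[3.2.0]heptenone
Product: 20 triethylsilyl enol ether (C2(OSiEt3)=C4, C5–H exo, C5–CH3 endo)
Conditions: Et3SiH, RhCl(PPh3)3 (cat.), toluene, 50 °C
Reagents that add atoms: triethylsilane, CC[SiH](CC)CC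
Why: Rhodium-catalysed 1,4-hydrosilylation of an enone puts hydride on C5 from the exo face (a centre erased in step 15) and silicon on oxygen, fixing the double bond at C2=C4; Et3SiH is preferred to gaseous Me3SiH, and the triethylsilyl enol ether can be purified and survives butyllithium.

Step 14
Reactants: 20 triethylsilyl enol ether; 21 1,1-dichloroethane
Product: 24 bicyclo[4.2.0]oct-3-en-2-one (C2=O, C3(CH3)=C4H, C5–CH3 endo), via 1,1-dichloroethyllithium 22 (not isolated), via chlorocyclopropane 23 (not isolated)
Conditions: MeCHCl2 (excess), nBuLi (slow addition), Et2O, −40 °C to rt; then toluene, Et3N (buffer), 110 °C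
Reagents that add atoms: 1,1-dichloroethane, CC(Cl)Cl
Why: Loss of LiCl from carbenoid 22 releases chloro(methyl)carbene, which adds in a concerted [2+1] manner to the only C=C of 20, the electron-rich C2=C4 bond, creating C2–C3 and C3–C4 in 23. On heating, chloride departs while the C2–C4 bond opens in a disrotatory cyclopropyl-to-allyl sense, pushed by the siloxy oxygen, and chloride then removes the silyl group to unveil C2(=O)–C3(CH3)=C4H. The closest known chemistry is the one-carbon homologation of cyclic silyl enol ethers with halocarbenes to 2-substituted cycloalkenones. The six-membered ring is made by enlargement and not by cyclisation: a three-membered ring is closed by cheletropic addition, and the bond it shares with the cyclopentane is then cut. No stereocentre is created, because C2, C3 and C4 all finish sp2, so neither the face of addition (expected exo, as the endo CH2OTBS arm fills the cup) nor the Cl/CH3 orientation at C3 affects the product, and C1, C5, C6, C7 and C8 are untouched. The selectivity required is cleavage of the shared bond only, secured by the donor oxygen on C2, while the slowly ionising adduct with exo chlorine is driven through at 110 °C.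

Step 15
Reactants: 24 bicyclo[4.2.0]oct-3-en-2-one
Product: 26 dienyl triflate (C2(OTf)=C3, C4=C5), via potassium dienolate 25 (not isolated)
Conditions: KN(SiMe3)2, THF, −78 to −20 °C; N-(5-chloro-2-pyridyl)bis(trifluoromethanesulfonimide), −78 to 0 °C
Reagents that add atoms: N-(5-chloro-2-pyridyl)bis(trifluoromethanesulfonimide), FC(F)(F)S(=O)(=O)N(c1ccc(Cl)cn1)S(=O)(=O)C(F)(F)F
Why: Vinylogous deprotonation and O-sulfonylation, in which the quaternary C1 leaves the exo C5–H as the only acidic hydrogen, so a single linear dienolate forms and its trapping on oxygen gives the 1,3-dienyl triflate while removing the C5 centre.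

Step 16
Reactants: 26 dienyl triflate
Product: 27 bicyclo[4.2.0]octa-2,4-diene TBS ether
Conditions: Pd(OAc)2 (cat.), PPh3, HCO2H, Et3N, DMF, 40 °C
Reagents that add atoms: none
Why: Palladium-catalysed formate reduction of an enol triflate (oxidative addition to zerovalent palladium, formate exchange, decarboxylation, reductive elimination) replaces OTf by H, and the low temperature guards against electrocyclic opening of the bicyclooctadiene.

Step 17
Reactants: 27 diene TBS ether
Product: 28 diene alcohol
Conditions: Bu4NF, THF, rt
Reagents that add atoms: none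
Why: Fluoride desilylation is non-acidic and leaves the diene and all stereocentres alone.

Step 18
Reactants: 28 diene alcohol
Product: 29 diene aldehyde (CHO endo on C7)
Conditions: Dess–Martin periodinane, pyridine, CH2Cl2, 0 °C to rt
Reagents that add atoms: none
Why: Pyridine-buffered Dess–Martin oxidation gives an aldehyde that cannot epimerise because C7 is quaternary.

Step 19
Reactants: 29 diene aldehyde; 30 methyl 2-methyl-3-oxopentanoate
Product: 32 aldol adduct (δ-hydroxy-β-keto ester, diastereomer mixture), via dilithio dianion 31 (not isolated)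
Conditions: 30, LiN(iPr)2 (2 equiv per 30), THF, −78 to 0 °C; then 29, −78 to −20 °C; aq NH4Cl
Reagents that add atoms: methyl 2-methyl-3-oxopentanoate, CCC(=O)C(C)C(=O)OC
Why: γ-Selective aldol addition of a β-keto ester dianion, whose more reactive terminal carbanion attacks the non-enolisable aldehyde; the three new centres form as a mixture and all become sp2 by step 21.

Step 20
Reactants: 32 aldol adduct
Product: 33 3,5-dioxo ester
Conditions: Dess–Martin periodinane, CH2Cl2, rt
Reagents that add atoms: none
Why: Dess–Martin oxidation of a β-hydroxy ketone to the 1,3-diketone is mild and compatible with the diene.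

Step 21
Reactants: 33 3,5-dioxo ester
Product: 34 4-hydroxy-3,5-dimethyl-2-pyrone bearing the bicyclic unit at C6
Conditions: DBU, toluene, rt to 40 °C
Reagents that add atoms: none
Why: Base-induced lactonisation, in which the enol oxygen of the ketone next to C7 attacks the methyl ester, methanol is lost and tautomerisation gives the aromatic 4-hydroxy-2-pyrone.

Step 22
Reactants: 34 4-hydroxy-2-pyrone
Product: 36 2-methoxy-3,5-dimethyl-4-pyrone diene, via pyrylium triflate 35 (not isolated)
Conditions: MeOTf (slight excess), CH2Cl2, 0 °C to rt; aq NaHCO3 wash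
Reagents that add atoms: methyl trifluoromethanesulfonate, COS(=O)(=O)C(F)(F)F
Why: O-Methylation of the neutral hydroxypyrone with a hard methylating agent occurs at the more basic lactone carbonyl oxygen, and deprotonation of the 4-hydroxy-2-methoxypyrylium salt at work-up gives the α-methoxy-γ-pyrone rather than the 4-methoxy-2-pyrone.

Step 23
Reactants: 36 2-methoxy-4-pyrone diene
Product: 37 target endoperoxide CNP0183511.1
Conditions: O2, methylene blue (cat.), visible light, CH2Cl2, 0 °C
Reagents that add atoms: dioxygen, O=O
Why: Photosensitised singlet-oxygen [4+2] cycloaddition to the cisoid cyclohexadiene bonds oxygen to C2 and C5 on the face carrying C1–CH3 and C6–H, since the other face is covered by the cyclobutane and its endo pyrone, which sets both remaining stereocentres.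

Compound list
1 | 5-methylhex-5-en-2-one | CC(=C)CCC(C)=O | starting material
2 | ethyl bromoacetate | CCOC(=O)CBr | starting material
3 | ethyl (bromozincio)acetate, Reformatsky reagent | CCOC(=O)C[Zn]Br | intermediate
4 | ethyl 3-hydroxy-3,6-dimethylhept-6-enoate (racemic) | CCOC(=O)CC(C)(O)CCC(C)=C | intermediate
5 | 3-hydroxy-3,6-dimethylhept-6-enoic acid (racemic) | OC(=O)CC(C)(O)CCC(C)=C | intermediate
6 | (3Z)-3,6-dimethylhepta-1,3,6-trien-1-one, vinylketene | O=C=C/C(C)=C\CC(C)=C | intermediate
7 | rac-1,4-dimethylbicyclo[3.2.0]hept-3-en-6-one (racemate, one enantiomer drawn) | O=C2C[C@@]3(C)CC=C(C)[C@@H]23 | intermediate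
8 | rac-endo-1,4-dimethylbicyclo[3.2.0]hept-3-en-6-ol (racemate, one enantiomer drawn) | O[C@H]2C[C@@]3(C)CC=C(C)[C@@H]23 | intermediate
9 | (1R,5S,6S)-1,4-dimethylbicyclo[3.2.0]hept-3-en-6-ol | O[C@H]2C[C@@]3(C)CC=C(C)[C@@H]23 | intermediate
10 | (1R,5S)-1,4-dimethylbicyclo[3.2.0]hept-3-en-6-one | O=C2C[C@@]3(C)CC=C(C)[C@@H]23 | intermediate
11 | lithium C7=C8 enolate of 10 | [Li+].[O-]C2=C[C@@]3(C)CC=C(C)[C@@H]23 | intermediate
12 | exo-C8-methyl cyclobutanone | O=C2[C@H](C)[C@@]3(C)CC=C(C)[C@@H]23 | intermediate
13 | C7 methoxymethylidene enol ether (E/Z mixture) | COC=C2[C@H](C)[C@@]3(C)CC=C(C)[C@@H]23 | intermediate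
14 | C7-carbaldehyde (C7 epimers) | O=CC2[C@H](C)[C@@]3(C)CC=C(C)[C@@H]23 | intermediate
15 | potassium enolate of 14 | [K+].[O-]C=C2[C@H](C)[C@@]3(C)CC=C(C)[C@@H]23 | intermediate
16 | quaternary aldehyde, C7 CH3 exo and CHO endo | O=C[C@@]2(C)[C@H](C)[C@@]3(C)CC=C(C)[C@@H]23 | intermediate
17 | neopentyl alcohol | OC[C@@]2(C)[C@H](C)[C@@]3(C)CC=C(C)[C@@H]23 | intermediate
18 | TBS ether of 17 | CC(C)(C)[Si](C)(C)OC[C@@]2(C)[C@H](C)[C@@]3(C)CC=C(C)[C@@H]23 | intermediate
19 | bicyclo[3.2.0]heptenone, C2=O, C4=C5 | CC(C)(C)[Si](C)(C)OC[C@@]2(C)[C@H](C)[C@@]3(C)C(=O)C=C(C)[C@@H]23 | intermediate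
20 | triethylsilyl enol ether, C2=C4, C5–CH3 endo | CC(C)(C)[Si](C)(C)OC[C@@]2(C)[C@H](C)[C@@]3(C)C(O[Si](CC)(CC)CC)=C[C@@H](C)[C@@H]23 | intermediate
21 | 1,1-dichloroethane | CC(Cl)Cl | starting material
22 | 1,1-dichloroethyllithium | [Li]C(C)(Cl)Cl | intermediate
23 | exo-fused 3-chloro-3-methyl-2-siloxycyclopropane (both C3 epimers) | CC(C)(C)[Si](C)(C)OC[C@@]2(C)[C@H](C)[C@@]3(C)[C@]4(O[Si](CC)(CC)CC)C(C)(Cl)[C@@H]4[C@@H](C)[C@@H]23 | intermediate
24 | bicyclo[4.2.0]oct-3-en-2-one | CC(C)(C)[Si](C)(C)OC[C@@]2(C)[C@H](C)[C@@]3(C)C(=O)C(C)=C[C@@H](C)[C@@H]23 | intermediate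
25 | potassium linear dienolate of 24 | [K+].CC(C)(C)[Si](C)(C)OC[C@@]2(C)[C@H](C)[C@@]3(C)C([O-])=C(C)C=C(C)[C@@H]23 | intermediate
26 | dienyl triflate | CC(C)(C)[Si](C)(C)OC[C@@]2(C)[C@H](C)[C@@]3(C)C(OS(=O)(=O)C(F)(F)F)=C(C)C=C(C)[C@@H]23 | intermediate
27 | bicyclo[4.2.0]octa-2,4-diene TBS ether | CC(C)(C)[Si](C)(C)OC[C@@]2(C)[C@H](C)[C@@]3(C)C=C(C)C=C(C)[C@@H]23 | intermediate
28 | diene alcohol | OC[C@@]2(C)[C@H](C)[C@@]3(C)C=C(C)C=C(C)[C@@H]23 | intermediate
29 | diene aldehyde | O=C[C@@]2(C)[C@H](C)[C@@]3(C)C=C(C)C=C(C)[C@@H]23 | intermediate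
30 | methyl 2-methyl-3-oxopentanoate | CCC(=O)C(C)C(=O)OC | starting material
31 | dilithio dianion of 30 | [Li+].[Li+].COC([O-])=C(C)C([O-])=CC | intermediate
32 | aldol adduct (mixture at the three side-chain centres) | COC(=O)C(C)C(=O)C(C)C(O)[C@@]2(C)[C@H](C)[C@@]3(C)C=C(C)C=C(C)[C@@H]23 | intermediate
33 | 3,5-dioxo ester | COC(=O)C(C)C(=O)C(C)C(=O)[C@@]2(C)[C@H](C)[C@@]3(C)C=C(C)C=C(C)[C@@H]23 | intermediate
34 | 4-hydroxy-3,5-dimethyl-6-substituted 2-pyrone | O=c1oc([C@@]2(C)[C@H](C)[C@@]3(C)C=C(C)C=C(C)[C@@H]23)c(C)c(O)c1C | intermediate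
35 | 4-hydroxy-2-methoxypyrylium triflate | COc1[o+]c([C@@]2(C)[C@H](C)[C@@]3(C)C=C(C)C=C(C)[C@@H]23)c(C)c(O)c1C.[O-]S(=O)(=O)C(F)(F)F | intermediate
36 | 2-methoxy-3,5-dimethyl-4-pyrone diene | COc1oc([C@@]2(C)[C@H](C)[C@@]3(C)C=C(C)C=C(C)[C@@H]23)c(C)c(=O)c1C | intermediate
37 | CNP0183511.1, C2/C5 endoperoxide | COc1oc([C@@]2(C)[C@H](C)[C@@]3(C)[C@@H]4OO[C@@](C)(C=C4C)[C@@H]23)c(C)c(=O)c1C | target

Total step count: 23. Longest linear sequence: 23 steps (1 to 37). Compounds 2, 21 and 30 are bought and enter directly.

Steps most likely to fail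

Risk 1, step 14. The short-lived carbenoid may decay by 1,2-hydrogen shift or butylation faster than it cyclopropanates the crowded C2=C4 bond next to quaternary C1. The adduct with exo chlorine may also resist ionisation. The fallback sets out from 20 and returns at 24, forming and cutting the same bonds. Dibromocarbene is more electrophilic and cannot undergo a hydrogen shift. Generated from CHBr3 and KOtBu in pentane at −20 °C to rt, it should give the dibromocyclopropane F1, in which one bromine is always endo. Gentle warming should then open F1 to the C3-bromo enone F2. Suzuki–Miyaura methylation (trimethylboroxine, Pd(dppf)Cl2, K2CO3, dioxane, 80 °C) then places the C3 methyl group and gives 24.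

Risk 2, step 12. Hydrogen abstraction at the neopentyl C2 methylene may be slow. Oxygen delivery to the tertiary C5 end of the allyl system, attack at the C5 methyl group or over-oxidation could then take over. The fallback sets out from 18 and returns at 19 by an ionic, regiodefined sequence.
- Epoxidation with mCPBA on the exo face should give the C4/C5 epoxide F3.
- Phenylselenide (PhSeSePh, NaBH4, EtOH) should open it at the less substituted C4 to the hydroxy selenide F4.
- H2O2 oxidation and selenoxide syn-elimination, which runs away from the carbinol carbon, should give the tertiary allylic alcohol F5 with the alkene at C2=C4.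
- Babler–Dauben oxidative transposition with pyridinium chlorochromate, C5H5NH[CrO3Cl], in CH2Cl2 moves oxygen to C2 and delivers 19.

Risk 3, step 15. Removal of the tertiary γ-hydrogen may be incomplete. Sulfonylation of an enolate oxygen flanked by quaternary C1 and the C3 methyl may also be sluggish. The fallback sets out from 24, returns at 27 and also replaces step 16.
- 1,2-Reduction with iBu2AlH (CH2Cl2, −78 °C), with hydride expected on the face carrying C1–CH3, should give the allylic alcohol F6.
- Acylation with methyl chloroformate and pyridine gives the methyl carbonate F7.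
- Palladium-catalysed 1,4-elimination of Tsuji–Trost type (Pd(PPh3)4, THF, 40 to 50 °C) ionises F7 anti to the carbonate. This places palladium on the face that carries the exo C5–H.
- Syn β-hydride elimination then gives diene 27.

Further compounds
F1 | step 14 | exo-fused 3,3-dibromo-2-siloxycyclopropane | CC(C)(C)[Si](C)(C)OC[C@@]2(C)[C@H](C)[C@@]3(C)[C@]4(O[Si](CC)(CC)CC)C(Br)(Br)[C@@H]4[C@@H](C)[C@@H]23
F2 | step 14 | C3-bromo bicyclo[4.2.0]oct-3-en-2-one | CC(C)(C)[Si](C)(C)OC[C@@]2(C)[C@H](C)[C@@]3(C)C(=O)C(Br)=C[C@@H](C)[C@@H]23
F3 | step 12 | exo C4/C5 epoxide of 18 | CC(C)(C)[Si](C)(C)OC[C@@]2(C)[C@H](C)[C@@]3(C)C[C@@H]4O[C@]4(C)[C@@H]23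
F4 | step 12 | C4 endo-phenylselanyl C5 exo-hydroxy compound | CC(C)(C)[Si](C)(C)OC[C@@]2(C)[C@H](C)[C@@]3(C)C[C@@H]([Se]c4ccccc4)[C@](C)(O)[C@@H]23
F5 | step 12 | tertiary allylic alcohol, C5 OH exo, C2=C4 | CC(C)(C)[Si](C)(C)OC[C@@]2(C)[C@H](C)[C@@]3(C)C=C[C@](C)(O)[C@@H]23
F6 | step 15 | C2 allylic alcohol, OH on the cyclobutane side | CC(C)(C)[Si](C)(C)OC[C@@]2(C)[C@H](C)[C@@]3(C)[C@@H](O)C(C)=C[C@@H](C)[C@@H]23
F7 | step 15 | C2 methyl carbonate of F6 | CC(C)(C)[Si](C)(C)OC[C@@]2(C)[C@H](C)[C@@]3(C)[C@@H](OC(=O)OC)C(C)=C[C@@H](C)[C@@H]23
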